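**Route overview**

- Cuts: the two C–Br bonds of ring B (the dibromophenol ring) go first. Ring B is then taken back to a cyclohexanone ring (phenolic C–OH to C=O, both ring C=C bonds to C–C). The bond from the ether oxygen to that ring is cut at the sp3 carbon alpha to the ketone, leaving a tribromo-methoxyphenol (ring A) and an α-chlorocyclohexanone.
- Ring A's phenol is traced back through its C–O bond to a formyl group; the O–CH3 bond and two C–Br bonds are then cut, ending at a commercial bromosalicylaldehyde.
- Enabling feature: in ring B the free OH sits on the carbon next to the ether-bearing carbon, and both bromines are ortho and para to that OH. This is the pattern of an aromatized and then brominated 2-aryloxycyclohexanone, so the ether oxygen can be joined to a saturated carbon and no aryl–O coupling has to be run beside five C–Br bonds.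
- Forward order: ring A is bought as an arene and fully substituted (steps 1 to 3); ring B is attached as a saturated six-membered ketone (step 4), aromatized (step 5) and brominated last (step 6).
- Stereochemistry: the target has no stereocentre; the single stereocentre of the chloroketone and of the aryloxy ketone is racemic and vanishes on aromatization.

Key step: step 5

Remark: both starting materials are taken as commercially available, and the chloroketone is used as the racemate.

**Route**

Step 1
Reactants: 1 2-bromo-6-hydroxybenzaldehyde
Product: 2 2,3,5-tribromo-6-hydroxybenzaldehyde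
Conditions: Br2 (2.2 equiv), NaOAc, AcOH, rt to 50 °C
Reagents that add atoms: bromine, BrBr
Why: Electrophilic aromatic bromination in which the phenol OH activates only its ortho and para carbons, the same two carbons that are meta to the formyl group and ortho/para to the bromine already present, so all directing effects agree.

Step 2
Reactants: 2 2,3,5-tribromo-6-hydroxybenzaldehyde
Product: 3 2,3,5-tribromo-6-methoxybenzaldehyde
Conditions: MeI, K2CO3, DMF, rt
Reagents that add atoms: iodomethane, CI
Why: Williamson O-methylation, in which the acidic tribromosalicylaldehyde OH is fully ionized by K2CO3 and the phenoxide is alkylated on oxygen by the unhindered methyl electrophile.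

Step 3
Reactants: 3 2,3,5-tribromo-6-methoxybenzaldehyde
Product: 5 2,3,5-tribromo-6-methoxyphenol, via aryl formate 4 (not isolated)
Conditions: mCPBA, CH2Cl2, 0 to 40 °C; then HCl (cat.), MeOH, rt
Reagents that add atoms: mCPBA (3-chloroperoxybenzoic acid), O=C(OO)c1cccc(Cl)c1
Why: Baeyer–Villiger (Dakin-type) oxidation in which, after the peracid adds to the formyl carbon, the aryl group assisted by its ortho methoxy donor should migrate to oxygen in preference to hydride, and the formate 4 is then cleaved by acid-catalysed transesterification with methanol.

Step 4
Reactants: 5 2,3,5-tribromo-6-methoxyphenol; 6 2-chlorocyclohexanone (racemic)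
Product: 7 2-(2,3,5-tribromo-6-methoxyphenoxy)cyclohexan-1-one (racemic)
Conditions: 6 (2 equiv), K2CO3, DMF, 60 °C
Reagents that add atoms: none
Why: Williamson-type SN2 displacement of chloride at a carbonyl-activated secondary carbon by a weakly basic phenoxide, which favours O-alkylation over enolization of the chloroketone; the new stereocentre forms as the racemate without control and is erased in step 5.

Step 5
Reactants: 7 2-(2,3,5-tribromo-6-methoxyphenoxy)cyclohexan-1-one (racemic)
Product: 10 2-(2,3,5-tribromo-6-methoxyphenoxy)phenol, via 2-aryloxycyclohex-2-enone 8 (not isolated), via cross-conjugated dienone 9 (not isolated)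
Conditions: I2 (20 mol %), DMSO, 90 °C
Reagents that add atoms: none
Why: Iodine-catalysed dehydrogenative aromatization with DMSO as terminal oxidant: I2 iodinates the enol at an α carbon and HI is lost to give enone 8, a second α-iodination and HI loss give dienone 9 (drawn as the 2,5-dienone), and 9 enolizes irreversibly to phenol 10 while DMSO turns HI back into I2. The closest known reaction type is the I2/DMSO aromatization of 2-substituted cyclohexanones and of cyclohexenones to ortho-substituted phenols. No ring closes and no skeletal bond forms; the six-membered ketone ring already present loses four hydrogens, two C=C bonds appear and the C=O becomes the phenolic C–OH, so the alkyl aryl ether becomes the diaryl ether. The aryloxy group sits on an α carbon, cannot leave as a β leaving group, and ends up ortho to the new OH whichever α carbon is iodinated first; the racemic stereocentre of 7 is erased and none is created. The chemoselectivity needed, oxidation of the ketone ring without touching the three aryl C–Br bonds or ring A, should hold because the enolizable ketone is the only site reactive toward electrophilic iodine, no low-valent metal or strong base is present, and the single hydrogen of ring A lies between two bromines on a deactivated ring.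

Step 6
Reactants: 10 2-(2,3,5-tribromo-6-methoxyphenoxy)phenol
Product: 11 2,4-dibromo-6-(2,3,5-tribromo-6-methoxyphenoxy)phenol (target)
Conditions: Br2 (2.1 equiv), NaOAc, AcOH, rt
Reagents that add atoms: bromine, BrBr
Why: Electrophilic aromatic bromination directed by the free OH of ring B to its para and ortho carbons, the aryloxy oxygen tied to the electron-poor ring A being the weaker director and ring A itself being deactivated and sterically blocked.

**Compound list**

1 | 2-bromo-6-hydroxybenzaldehyde | O=Cc1c(O)cccc1Br | starting material
2 | 2,3,5-tribromo-6-hydroxybenzaldehyde | O=Cc1c(O)c(Br)cc(Br)c1Br | intermediate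
3 | 2,3,5-tribromo-6-methoxybenzaldehyde | COc1c(Br)cc(Br)c(Br)c1C=O | intermediate
4 | 2,3,5-tribromo-6-methoxyphenyl formate | COc1c(Br)cc(Br)c(Br)c1OC=O | intermediate
5 | 2,3,5-tribromo-6-methoxyphenol | COc1c(Br)cc(Br)c(Br)c1O | intermediate
6 | 2-chlorocyclohexanone (racemic) | O=C1CCCCC1Cl | starting material
7 | 2-(2,3,5-tribromo-6-methoxyphenoxy)cyclohexan-1-one (racemic) | COc1c(Br)cc(Br)c(Br)c1OC1CCCCC1=O | intermediate
8 | 2-(2,3,5-tribromo-6-methoxyphenoxy)cyclohex-2-en-1-one | COc1c(Br)cc(Br)c(Br)c1OC1=CCCCC1=O | intermediate
9 | 2-(2,3,5-tribromo-6-methoxyphenoxy)cyclohexa-2,5-dien-1-one | COc1c(Br)cc(Br)c(Br)c1OC1=CCC=CC1=O | intermediate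
10 | 2-(2,3,5-tribromo-6-methoxyphenoxy)phenol | COc1c(Br)cc(Br)c(Br)c1Oc1ccccc1O | intermediate
11 | 2,4-dibromo-6-(2,3,5-tribromo-6-methoxyphenoxy)phenol | COc1c(Br)cc(Br)c(Br)c1Oc1cc(Br)cc(Br)c1O | target

Total step count: 6. Longest linear sequence: 6 steps (1 to 11; 6 enters as bought).

**Steps most likely to fail**

First, step 5. The ether-bearing α carbon may be oxidized by I2/DMSO (Kornblum-type attack followed by loss of the aryloxy group), the dehydrogenation may stall after the first double bond, or the new electron-rich phenol ring may be iodinated. The fallback brings ring B in as an arene. Setting out from phenol 5, nucleophilic aromatic substitution on 2-fluorobenzaldehyde (K2CO3, DMAc, 130 °C) should give 2-(2,3,5-tribromo-6-methoxyphenoxy)benzaldehyde F1. Baeyer–Villiger oxidation with mCPBA should give 2-(2,3,5-tribromo-6-methoxyphenoxy)phenyl formate F2, and acid-catalysed methanolysis comes back to the route at phenol 10.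

Second, step 4. Substitution by the di-ortho-substituted, weakly nucleophilic phenoxide may be slow and be overtaken by base-induced self-condensation or Favorskii-type breakdown of the chloroketone. The fallback sets out from phenol 5 and uses cyclohexene oxide, which is stable to base and tolerates forcing conditions (K2CO3, DMF, 110 °C). Anti opening by the phenoxide should give trans-2-(2,3,5-tribromo-6-methoxyphenoxy)cyclohexan-1-ol F3 (racemic). Oxidation of the secondary alcohol with Dess–Martin periodinane comes back to the route at ketone 7.

Third, step 3. In the electron-poor, doubly ortho-substituted aldehyde, hydride migration may compete with aryl migration, so that the aldehyde is over-oxidized to the benzoic acid instead of undergoing oxygen insertion. The fallback sets out from aldehyde 3 and goes through a methyl ketone, where no hydride can migrate and aryl outruns methyl. MeMgBr in THF at −78 °C should give 1-(2,3,5-tribromo-6-methoxyphenyl)ethan-1-ol F4 (racemic), and Dess–Martin oxidation should give 1-(2,3,5-tribromo-6-methoxyphenyl)ethan-1-one F5. Baeyer–Villiger oxidation with CF3CO3H in buffered CH2Cl2 should give 2,3,5-tribromo-6-methoxyphenyl acetate F6, and methanolysis with K2CO3 in MeOH comes back to the route at phenol 5.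

**Further compounds**

F1 | step 5 | 2-(2,3,5-tribromo-6-methoxyphenoxy)benzaldehyde | COc1c(Br)cc(Br)c(Br)c1Oc1ccccc1C=O
F2 | step 5 | 2-(2,3,5-tribromo-6-methoxyphenoxy)phenyl formate | COc1c(Br)cc(Br)c(Br)c1Oc1ccccc1OC=O
F3 | step 4 | trans-2-(2,3,5-tribromo-6-methoxyphenoxy)cyclohexan-1-ol (racemic, one enantiomer drawn) | O[C@@H]1CCCC[C@H]1Oc1c(OC)c(Br)cc(Br)c1Br
F4 | step 3 | 1-(2,3,5-tribromo-6-methoxyphenyl)ethan-1-ol (racemic) | COc1c(Br)cc(Br)c(Br)c1C(C)O
F5 | step 3 | 1-(2,3,5-tribromo-6-methoxyphenyl)ethan-1-one | COc1c(Br)cc(Br)c(Br)c1C(C)=O
F6 | step 3 | 2,3,5-tribromo-6-methoxyphenyl acetate | COc1c(Br)cc(Br)c(Br)c1OC(C)=O
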